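Assumption: the SMILES is read as (2R,3R,4R) in the upper unit and (2R,3R) in the lower unit, i.e. (−)-epicatechin-(4β→8)-(−)-epiafzelechin; all phenols are carried as benzyl ethers.

## Retrosynthetic overview

1. Target 17 ⇐ hepta-O-benzyl ether 16 by global hydrogenolysis.
2. 16 ⇐ aldehyde 7 + epoxide 13 in one flask: Friedel–Crafts closure of C4'–C4a' (ring F), Friedel–Crafts closure of C4–C4a (ring C), then capture of the C4 cation by C8 of the new lower unit.
3. 7 and 13 ⇐ threo aryl ethers 6 and 11 (ester → CHO; ester → diol → terminal epoxide). All C2/C3 centres are set before any ring exists.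
4. 6 and 11 ⇐ SN2 opening of cis-glycidates 4 and 10 by 3,5-bis(benzyloxy)phenol (cis-epoxide + inversion = threo = later 2,3-cis).
5. 4 and 10 ⇐ Jacobsen epoxidation of Z-cinnamates 3 and 9 ⇐ Still–Gennari olefination of aldehydes 1 and 8. Aromatic rings A, B, D, E are bought; rings F and C are both formed in step 10.

## Route

Step 1
Reactants: 1 3,4-bis(benzyloxy)benzaldehyde; 2 ethyl [bis(2,2,2-trifluoroethoxy)phosphoryl]acetate
Product: 3 ethyl (2Z)-3-[3,4-bis(benzyloxy)phenyl]prop-2-enoate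
Conditions: KHMDS, 18-crown-6, THF, −78 °C
Reagents that add atoms: none
Why: Still–Gennari variant of the Horner–Wadsworth–Emmons olefination, in which the electron-poor phosphonate eliminates fast from the kinetic adduct and gives the Z-cinnamate with high selectivity for aryl aldehydes; no stereocentre is formed.

Step 2
Reactants: 3 ethyl (2Z)-3-[3,4-bis(benzyloxy)phenyl]prop-2-enoate
Product: 4 ethyl (2S,3S)-3-[3,4-bis(benzyloxy)phenyl]oxirane-2-carboxylate (cis)
Conditions: (S,S)-Jacobsen Mn(salen)Cl (5 mol %), 4-phenylpyridine N-oxide (25 mol %), aq. NaOCl (pH 11.3), CH2Cl2, 0 °C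
Reagents that add atoms: sodium hypochlorite, [Na+].[O-]Cl
Why: Jacobsen–Katsuki epoxidation, for which cis-cinnamate esters (including 4-alkoxy ones) are privileged substrates; the (S,S)-catalyst sets both centres as (2S,3S) by oxygen delivery to one enantioface, and the minor trans-epoxide is removed by chromatography.

Step 3
Reactants: 4 ethyl (2S,3S)-3-[3,4-bis(benzyloxy)phenyl]oxirane-2-carboxylate; 5 3,5-bis(benzyloxy)phenol
Product: 6 ethyl (2S,3R)-3-[3,5-bis(benzyloxy)phenoxy]-3-[3,4-bis(benzyloxy)phenyl]-2-hydroxypropanoate (threo)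
Conditions: Cs2CO3 (20 mol %), DMF, 50 °C
Reagents that add atoms: none
Why: base-catalysed SN2 opening of a glycidic ester by a phenoxide at the benzylic carbon, which inverts C3 (S → R) and leaves C2 untouched, so the aryloxy and hydroxy groups are threo; no Lewis acid is present, which disfavours ionisation of the electron-rich benzylic carbon.

Step 4
Reactants: 6 ethyl (2S,3R)-3-[3,5-bis(benzyloxy)phenoxy]-3-[3,4-bis(benzyloxy)phenyl]-2-hydroxypropanoate
Product: 7 (2S,3R)-3-[3,5-bis(benzyloxy)phenoxy]-3-[3,4-bis(benzyloxy)phenyl]-2-hydroxypropanal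
Conditions: DIBAL-H (2.2 equiv), CH2Cl2, −78 °C; Rochelle salt work-up; used crude
Reagents that add atoms: none
Why: low-temperature DIBAL-H partial reduction, in which the aluminium hemiacetal chelated by the neighbouring aluminium alkoxide survives at −78 °C and releases the aldehyde only on work-up; no stereocentre is touched.

Step 5
Reactants: 8 4-(benzyloxy)benzaldehyde; 2 ethyl [bis(2,2,2-trifluoroethoxy)phosphoryl]acetate
Product: 9 ethyl (2Z)-3-[4-(benzyloxy)phenyl]prop-2-enoate
Conditions: KHMDS, 18-crown-6, THF, −78 °C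
Reagents that add atoms: none
Why: Still–Gennari olefination as in step 1, giving the Z-alkene under kinetic control; no stereocentre is formed.

Step 6
Reactants: 9 ethyl (2Z)-3-[4-(benzyloxy)phenyl]prop-2-enoate
Product: 10 ethyl (2S,3S)-3-[4-(benzyloxy)phenyl]oxirane-2-carboxylate (cis)
Conditions: (S,S)-Jacobsen Mn(salen)Cl (5 mol %), 4-phenylpyridine N-oxide (25 mol %), aq. NaOCl (pH 11.3), CH2Cl2, 0 °C
Reagents that add atoms: sodium hypochlorite, [Na+].[O-]Cl
Why: Jacobsen–Katsuki epoxidation of a cis-4-alkoxycinnamate, with the (S,S)-catalyst setting both centres as (2S,3S) exactly as in step 2.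

Step 7
Reactants: 10 ethyl (2S,3S)-3-[4-(benzyloxy)phenyl]oxirane-2-carboxylate; 5 3,5-bis(benzyloxy)phenol
Product: 11 ethyl (2S,3R)-3-[3,5-bis(benzyloxy)phenoxy]-3-[4-(benzyloxy)phenyl]-2-hydroxypropanoate (threo)
Conditions: Cs2CO3 (20 mol %), DMF, 50 °C
Reagents that add atoms: none
Why: phenoxide SN2 epoxide opening at the benzylic carbon with inversion (C3 S → R) and retention at C2, as in step 3.

Step 8
Reactants: 11 ethyl (2S,3R)-3-[3,5-bis(benzyloxy)phenoxy]-3-[4-(benzyloxy)phenyl]-2-hydroxypropanoate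
Product: 12 (2R,3R)-3-[3,5-bis(benzyloxy)phenoxy]-3-[4-(benzyloxy)phenyl]propane-1,2-diol
Conditions: NaBH4, EtOH/THF, 0 °C → rt
Reagents that add atoms: none
Why: borohydride reduction of an α-hydroxy ester, which is activated by the α-oxygen, to the 1,2-diol; the stereocentres are untouched (the C2 descriptor changes only because the priorities change).

Step 9
Reactants: 12 (2R,3R)-3-[3,5-bis(benzyloxy)phenoxy]-3-[4-(benzyloxy)phenyl]propane-1,2-diol
Product: 13 (2R)-2-{(R)-[3,5-bis(benzyloxy)phenoxy][4-(benzyloxy)phenyl]methyl}oxirane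
Conditions: PPh3, DIAD, toluene, 0 → 80 °C
Reagents that add atoms: none
Why: Mitsunobu cyclodehydration of a 1,2-diol, in which the unhindered primary hydroxyl is activated and displaced by the secondary oxygen, so no bond to either stereocentre is broken and both stay R.

Step 10
Reactants: 7 (2S,3R)-3-[3,5-bis(benzyloxy)phenoxy]-3-[3,4-bis(benzyloxy)phenyl]-2-hydroxypropanal; 13 (2R)-2-{(R)-[3,5-bis(benzyloxy)phenoxy][4-(benzyloxy)phenyl]methyl}oxirane
Product: 16 5,7,3',4'-tetra-O-benzyl-epicatechin-(4β→8)-5,7,4'-tri-O-benzyl-epiafzelechin, via 5,7,4'-tri-O-benzyl-epiafzelechin 14 (not isolated), via tetra-O-benzyl-2,3-cis-flavan-3,4-diol 15 (not isolated)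
Conditions: BF3·OEt2 (30 mol %), 4 Å MS, CH2Cl2, −78 °C: 13 (3 equiv) first, then 7 added slowly, −78 → −30 °C, one flask
Reagents that add atoms: none
Why: Proposed new method: BF3 first drives 6-endo Friedel–Crafts opening of the terminal epoxide of 13 by the ortho carbon of its phloroglucinol-type aryl ether to give 14 (ring F; closest known reaction: Lewis-acid or Au(III)-catalysed cyclisation of aryl glycidyl ethers to chroman-3-ols), the same acid then closes ring C of 7 by intramolecular Friedel–Crafts hydroxyalkylation onto the aldehyde to give 15, which ionises at C4 like a leucoanthocyanidin (closest known reaction: Lewis-acid condensation of flavan-3,4-diols or their C4 ethers with benzylated flavan-3-ols), and the cation is trapped by C8 of 14 (kept in excess to suppress self-condensation) anti to the axial 3-OH of the 2,3-cis ring, which sets C4 as R (4β, 3,4-trans) under substrate control, while the four C2/C3 centres are untouched because only C–C bonds remote from them are made.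

Step 11
Reactants: 16 5,7,3',4'-tetra-O-benzyl-epicatechin-(4β→8)-5,7,4'-tri-O-benzyl-epiafzelechin
Product: 17 (−)-epicatechin-(4β→8)-(−)-epiafzelechin (CNP0299023.1)
Conditions: H2 (1 atm), 20% Pd(OH)2/C, THF/MeOH/H2O, rt
Reagents that add atoms: none
Why: hydrogenolysis of the seven aryl benzyl ethers over Pearlman's catalyst under neutral conditions, which leaves the acid- and base-sensitive interflavan bond and all five stereocentres unchanged.

## Compound list

1 | 3,4-bis(benzyloxy)benzaldehyde | O=Cc1ccc(OCc2ccccc2)c(OCc2ccccc2)c1 | starting material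
2 | ethyl [bis(2,2,2-trifluoroethoxy)phosphoryl]acetate | CCOC(=O)CP(=O)(OCC(F)(F)F)OCC(F)(F)F | starting material
3 | ethyl (2Z)-3-[3,4-bis(benzyloxy)phenyl]prop-2-enoate | CCOC(=O)/C=C\c1ccc(OCc2ccccc2)c(OCc2ccccc2)c1 | intermediate
4 | ethyl (2S,3S)-3-[3,4-bis(benzyloxy)phenyl]oxirane-2-carboxylate (cis) | CCOC(=O)[C@H]1O[C@H]1c1ccc(OCc2ccccc2)c(OCc2ccccc2)c1 | intermediate
5 | 3,5-bis(benzyloxy)phenol | Oc1cc(OCc2ccccc2)cc(OCc2ccccc2)c1 | starting material
6 | ethyl (2S,3R)-3-[3,5-bis(benzyloxy)phenoxy]-3-[3,4-bis(benzyloxy)phenyl]-2-hydroxypropanoate | CCOC(=O)[C@@H](O)[C@@H](c1ccc(OCc2ccccc2)c(OCc2ccccc2)c1)Oc1cc(OCc2ccccc2)cc(OCc2ccccc2)c1 | intermediate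
7 | (2S,3R)-3-[3,5-bis(benzyloxy)phenoxy]-3-[3,4-bis(benzyloxy)phenyl]-2-hydroxypropanal | O=C[C@@H](O)[C@@H](c1ccc(OCc2ccccc2)c(OCc2ccccc2)c1)Oc1cc(OCc2ccccc2)cc(OCc2ccccc2)c1 | intermediate
8 | 4-(benzyloxy)benzaldehyde | O=Cc1ccc(OCc2ccccc2)cc1 | starting material
9 | ethyl (2Z)-3-[4-(benzyloxy)phenyl]prop-2-enoate | CCOC(=O)/C=C\c1ccc(OCc2ccccc2)cc1 | intermediate
10 | ethyl (2S,3S)-3-[4-(benzyloxy)phenyl]oxirane-2-carboxylate (cis) | CCOC(=O)[C@H]1O[C@H]1c1ccc(OCc2ccccc2)cc1 | intermediate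
11 | ethyl (2S,3R)-3-[3,5-bis(benzyloxy)phenoxy]-3-[4-(benzyloxy)phenyl]-2-hydroxypropanoate | CCOC(=O)[C@@H](O)[C@@H](c1ccc(OCc2ccccc2)cc1)Oc1cc(OCc2ccccc2)cc(OCc2ccccc2)c1 | intermediate
12 | (2R,3R)-3-[3,5-bis(benzyloxy)phenoxy]-3-[4-(benzyloxy)phenyl]propane-1,2-diol | OC[C@@H](O)[C@@H](c1ccc(OCc2ccccc2)cc1)Oc1cc(OCc2ccccc2)cc(OCc2ccccc2)c1 | intermediate
13 | (2R)-2-{(R)-[3,5-bis(benzyloxy)phenoxy][4-(benzyloxy)phenyl]methyl}oxirane | C1O[C@H]1[C@@H](c1ccc(OCc2ccccc2)cc1)Oc1cc(OCc2ccccc2)cc(OCc2ccccc2)c1 | intermediate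
14 | (2R,3R)-5,7-bis(benzyloxy)-2-[4-(benzyloxy)phenyl]chroman-3-ol (5,7,4'-tri-O-benzyl-epiafzelechin) | c1ccccc1COc1ccc([C@H]2Oc3cc(OCc4ccccc4)cc(OCc4ccccc4)c3C[C@H]2O)cc1 | intermediate
15 | (2R,3R)-5,7-bis(benzyloxy)-2-[3,4-bis(benzyloxy)phenyl]chromane-3,4-diol (2,3-cis, both C4 epimers) | OC1c2c(OCc3ccccc3)cc(OCc3ccccc3)cc2O[C@H](c2ccc(OCc3ccccc3)c(OCc3ccccc3)c2)[C@@H]1O | intermediate
16 | (2R,3R,4R)-5,7-bis(benzyloxy)-2-[3,4-bis(benzyloxy)phenyl]-4-{(2R,3R)-5,7-bis(benzyloxy)-2-[4-(benzyloxy)phenyl]-3-hydroxychroman-8-yl}chroman-3-ol | c1ccccc1COc1ccc([C@H]2Oc3c(c(OCc4ccccc4)cc(OCc4ccccc4)c3[C@H]3c4c(OCc5ccccc5)cc(OCc5ccccc5)cc4O[C@H](c4ccc(OCc5ccccc5)c(OCc5ccccc5)c4)[C@@H]3O)C[C@H]2O)cc1 | intermediate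
17 | (2R,3R,4R)-2-(3,4-dihydroxyphenyl)-4-[(2R,3R)-3,5,7-trihydroxy-2-(4-hydroxyphenyl)chroman-8-yl]chromane-3,5,7-triol | Oc1ccc([C@H]2Oc3c(c(O)cc(O)c3[C@H]3c4c(O)cc(O)cc4O[C@H](c4ccc(O)c(O)c4)[C@@H]3O)C[C@H]2O)cc1 | target

## Step count and risks

Total steps: 11 (upper arm steps 1–4, lower arm steps 5–9, common steps 10–11).
Longest linear sequence: 7 steps (8 → 9 → 10 → 11 → 12 → 13 → 16 → 17).

Most likely to fail, in order:

(i) Step 10. Three acid-driven events must occur in the right order in one flask. The risks are ionisation of the acyclic benzylic aryl ethers before ring closure, attack of the C4 cation on uncyclised 13 (which would give some 4→6 isomer), and oligomerisation. The fallback sets out from 7 and 13 and returns at 16. Epoxide 13 is cyclised alone with catalytic BF3·OEt2 at −78 °C and 14 is isolated. Aldehyde 7 is cyclised separately with a mild acid in CH2Cl2 containing excess 2-ethoxyethanol, so that the C4 cation formed via 15 is capped as the stable ether (2R,3R,4S)-5,7-bis(benzyloxy)-2-[3,4-bis(benzyloxy)phenyl]-4-(2-ethoxyethoxy)chroman-3-ol F1. F1 is then coupled with 14 (excess) under catalytic TMSOTf at −78 °C, the standard activation of a C4 ether, to give 16.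

(ii) Step 3 (step 7 carries the same risk, less severe because its aryl group is less electron-rich). Phenoxide could attack C2 instead of C3, or partial ionisation of the benzylic carbon could erode inversion. The fallback sets out from 4 and returns at 7. The ester of 4 is reduced first with NaBH4 to the cis-epoxy alcohol [(2R,3S)-3-[3,4-bis(benzyloxy)phenyl]oxiran-2-yl]methanol F2. F2 is opened with phenol 5 under aqueous NaOH in t-BuOH at 60 °C, conditions under which phenoxides open 3-arylglycidols at the benzylic carbon with inversion, giving (2R,3R)-3-[3,5-bis(benzyloxy)phenoxy]-3-[3,4-bis(benzyloxy)phenyl]propane-1,2-diol F3. Only the primary hydroxyl of F3 is then oxidised with TEMPO/PhI(OAc)2 to give 7.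

(iii) Step 4. Over-reduction to the diol and the sensitivity of the free α-hydroxy aldehyde are the concerns. The fallback sets out from 6 and returns at 7. Ester 6 is converted with MeNHOMe·HCl and i-PrMgCl (THF, −20 °C) into the Weinreb amide (2S,3R)-3-[3,5-bis(benzyloxy)phenoxy]-3-[3,4-bis(benzyloxy)phenyl]-2-hydroxy-N-methoxy-N-methylpropanamide F4. F4 is reduced with LiAlH4 at −78 °C; the chelated tetrahedral intermediate cannot collapse before work-up, so reduction stops at aldehyde 7, which is taken directly into step 10.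

## Further compounds

F1 | step 10 | (2R,3R,4S)-5,7-bis(benzyloxy)-2-[3,4-bis(benzyloxy)phenyl]-4-(2-ethoxyethoxy)chroman-3-ol | CCOCCO[C@H]1c2c(OCc3ccccc3)cc(OCc3ccccc3)cc2O[C@H](c2ccc(OCc3ccccc3)c(OCc3ccccc3)c2)[C@@H]1O
F2 | step 3 | [(2R,3S)-3-[3,4-bis(benzyloxy)phenyl]oxiran-2-yl]methanol | OC[C@H]1O[C@H]1c1ccc(OCc2ccccc2)c(OCc2ccccc2)c1
F3 | step 3 | (2R,3R)-3-[3,5-bis(benzyloxy)phenoxy]-3-[3,4-bis(benzyloxy)phenyl]propane-1,2-diol | OC[C@@H](O)[C@@H](c1ccc(OCc2ccccc2)c(OCc2ccccc2)c1)Oc1cc(OCc2ccccc2)cc(OCc2ccccc2)c1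
F4 | step 4 | (2S,3R)-3-[3,5-bis(benzyloxy)phenoxy]-3-[3,4-bis(benzyloxy)phenyl]-2-hydroxy-N-methoxy-N-methylpropanamide | CON(C)C(=O)[C@@H](O)[C@@H](c1ccc(OCc2ccccc2)c(OCc2ccccc2)c1)Oc1cc(OCc2ccccc2)cc(OCc2ccccc2)c1
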